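**Retrosynthetic overview**

1. Numbering runs from C1 (ester C=O) to C16 (CHPh). The only ring is the 1,2-dioxane O1–O2–C3–C4–C5–C6, and the SMILES reads as 3S,4R,6S,8R,15Z.
2. Feature: C6 is fully substituted, carrying CH3, the C5 and C7 methylenes and O1. It is therefore the tertiary radical formed by adding H• to a C6=CH2 group, and its peroxide oxygen O2 can reach the C3 ketone through a six-membered ring.
3. Late disconnections: the C15=C16 Z-alkene comes from the alkyne, because a styrene would not survive a cobalt hydride. The O2–C3 hemiketal comes from the γ-hydroperoxy β-keto ester, and the C6–O1 bond from the methylidene keto ester, O2 and Et3SiH.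
4. Keto ester: C2–C3 by malonate acylation and C4–C5 by auxiliary-controlled alkylation, which sets C4. C6=CH2 comes from α-methylenation of the C5 aldehyde. C10–C11 comes from copper-catalysed coupling of (S)-citronellyl Grignard, which brings C8, with a phenylacetylene-derived bromide.
5. Ring order: the single ring closes in step 11, after the C6–O bond exists, and C3 settles under anomeric (thermodynamic) control.

Key step: step 10

Remark on the chemistry: C4 is fixed by an auxiliary and not left to late equilibration. Both C4 epimers of the 6S dioxanol can adopt a chair with equatorial 4-CH3 and axial OH. They differ only in whether C6-CH3 or C6-CH2R is axial, so thermodynamics should hardly tell them apart.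

**Step 1**
Reactants: 1 phenylacetylene; 2 1,4-dibromobutane
Product: 4 (6-bromohex-1-yn-1-yl)benzene, via lithium phenylacetylide 3 (not isolated)
Conditions: n-BuLi, THF, −78 °C; then 2 (3 equiv), DMPU, −78 °C → rt
Reagents that add atoms: 1,4-dibromobutane (2), BrCCCCBr
Why: SN2 alkylation of a lithium acetylide with a primary bromide, in which DMPU raises the acetylide reactivity and the excess dibromide (distilled off afterwards) keeps double alkylation down.

**Step 2**
Reactants: 5 (S)-citronellyl bromide [(6S)-8-bromo-2,6-dimethyloct-2-ene]; 4 (6-bromohex-1-yn-1-yl)benzene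
Product: 7 [(9R)-9,13-dimethyltetradec-12-en-1-yn-1-yl]benzene, via (S)-citronellylmagnesium bromide 6 (not isolated)
Conditions: Mg, THF, rt → 40 °C; then 4, Li2CuCl4 (3 mol %), NMP, THF, 0 °C → rt
Reagents that add atoms: none
Why: Copper-catalysed Kochi-type sp3–sp3 cross-coupling of a primary Grignard reagent with a primary bromide forms C10–C11; the methyl-bearing centre (C8 of the target) comes from the chiral pool, sits two carbons from the C–Mg bond and is not touched, and an internal 1-arylalkyne is inert to the catalytic cuprate.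

**Step 3**
Reactants: 7 [(9R)-9,13-dimethyltetradec-12-en-1-yn-1-yl]benzene
Product: 9 (4R)-4-methyl-12-phenyldodec-11-ynal, via 2,3-diol 8 (not isolated)
Conditions: OsO4 (2 mol %), NaIO4 (4 equiv), 2,6-lutidine, dioxane/H2O, rt
Reagents that add atoms: osmium tetroxide, O=[Os](=O)(=O)=O (delivers the oxygen); sodium periodate, [Na+].[O-]I(=O)(=O)=O (terminal oxidant that restores it)
Why: Lemieux–Johnson cleavage, in which OsO4 dihydroxylates the electron-rich trisubstituted alkene much faster than the aryl alkyne and periodate cleaves the diol to the C5 aldehyde and acetone, with 2,6-lutidine holding back over-oxidation.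

**Step 4**
Reactants: 9 (4R)-4-methyl-12-phenyldodec-11-ynal; 10 formaldehyde
Product: 11 (4R)-4-methyl-2-methylidene-12-phenyldodec-11-ynal
Conditions: 37% aq. 10, pyrrolidine (10 mol %), EtCO2H (10 mol %), i-PrOH, 45 °C
Reagents that add atoms: formaldehyde (10), C=O
Why: Amine/acid-catalysed Mannich condensation–elimination (organocatalytic α-methylenation of an aldehyde) places the methylidene carbon on C6, and the C8 centre is γ to the carbonyl group and therefore not enolisable.

**Step 5**
Reactants: 11 (4R)-4-methyl-2-methylidene-12-phenyldodec-11-ynal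
Product: 12 (4R)-4-methyl-2-methylidene-12-phenyldodec-11-yn-1-ol
Conditions: NaBH4, CeCl3·7H2O, MeOH, 0 °C
Reagents that add atoms: none
Why: Luche reduction delivers hydride 1,2 to the enal, so the 1,1-disubstituted alkene and the alkyne stay.

**Step 6**
Reactants: 12 (4R)-4-methyl-2-methylidene-12-phenyldodec-11-yn-1-ol
Product: 13 [(9R)-11-(bromomethyl)-9-methyldodec-11-en-1-yn-1-yl]benzene
Conditions: CBr4, PPh3, CH2Cl2, 0 °C
Reagents that add atoms: carbon tetrabromide, BrC(Br)(Br)Br
Why: Appel bromination under neutral conditions, where direct and allylic-shift substitution lead to the same 2-substituted allyl bromide, so regiochemistry is not an issue.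

**Step 7**
Reactants: 14 (S)-4-benzyl-3-propionyloxazolidin-2-one; 13 [(9R)-11-(bromomethyl)-9-methyldodec-11-en-1-yn-1-yl]benzene
Product: 16 (S)-4-benzyl-3-[(2R,6R)-2,6-dimethyl-4-methylidene-14-phenyltetradec-13-ynoyl]oxazolidin-2-one, via sodium Z-enolate 15 (not isolated)
Conditions: 14 (1.5 equiv), NaN(SiMe3)2, THF, −78 °C; then 13, −78 → −30 °C
Reagents that add atoms: (S)-4-benzyl-3-propionyloxazolidin-2-one (14), CCC(=O)N1[C@@H](Cc2ccccc2)COC1=O
Why: Evans asymmetric alkylation, in which the chelated sodium Z-enolate is shielded on one face by the benzyl group of the (S)-oxazolidinone, so the reactive allylic bromide bonds to the opposite face and sets the 2R centre (C4 of the target), any minor diastereomer being removable by chromatography.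

**Step 8**
Reactants: 16 (S)-4-benzyl-3-[(2R,6R)-2,6-dimethyl-4-methylidene-14-phenyltetradec-13-ynoyl]oxazolidin-2-one
Product: 18 (2R,6R)-2,6-dimethyl-4-methylidene-14-phenyltetradec-13-ynoic acid, via peroxy acid 17 (not isolated)
Conditions: LiOH, 30% H2O2, THF/H2O, 0 °C; Na2SO3; then 1 M HCl
Reagents that add atoms: hydrogen peroxide, OO
Why: Hydroperoxide-mediated cleavage of the N-acyl oxazolidinone, in which the small, weakly basic LiOOH attacks the exocyclic carbonyl group without enolising the α-centre and sulfite reduces the percarboxylate before it can epoxidise the alkene.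

**Step 9**
Reactants: 18 (2R,6R)-2,6-dimethyl-4-methylidene-14-phenyltetradec-13-ynoic acid; 19 potassium methyl malonate
Product: 21 methyl (4R,8R)-4,8-dimethyl-6-methylidene-3-oxo-16-phenylhexadec-15-ynoate, via acyl imidazolide 20 (not isolated)
Conditions: CDI, THF, rt; then 19, MgCl2, Et3N, THF/MeCN, rt; cold 1 M HCl work-up
Reagents that add atoms: potassium methyl malonate (19), [K+].COC(=O)CC(=O)[O-]
Why: Masamune–Brooks two-carbon homologation, in which the acyl imidazolide C-acylates the magnesium enolate of methyl malonate with loss of CO2 under nearly neutral conditions and the product rests as the magnesium chelate of its C2 enolate, which shields the C4 centre from epimerisation.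

**Step 10**
Reactants: 21 methyl (4R,8R)-4,8-dimethyl-6-methylidene-3-oxo-16-phenylhexadec-15-ynoate; 22 dioxygen; 23 triethylsilane
Product: 24 methyl (4R,6S,8R)-4,6,8-trimethyl-3-oxo-16-phenyl-6-[(triethylsilyl)peroxy]hexadec-15-ynoate (carried on in admixture with its 6R epimer)
Conditions: Co(thd)2 [thd = 2,2,6,6-tetramethylheptane-3,5-dionate] (10 mol %), 23 (2.5 equiv), 22 (1 atm), ClCH2CH2Cl, rt
Reagents that add atoms: dioxygen (22), O=O; triethylsilane (23), CC[SiH](CC)CC
Why: Silane and O2 turn the divalent cobalt diketonate into a trivalent cobalt hydride that passes a hydrogen atom to the unsubstituted CH2 terminus of the C6 methylidene; the tertiary C6 radical is captured by O2, and Et3SiH exchanges with the resulting cobalt peroxide to release the C6–OO–SiEt3 group and regenerate the hydride. The closest known reaction type is the Mukaiyama–Isayama hydrosilylperoxidation of 1,1-disubstituted alkenes. No ring closes here, because silylation keeps the peroxide oxygen from adding to the C3 ketone until step 11. The new C6 stereocentre is not controlled, since the planar radical lies in a flexible chain two bonds from both C4 and C8, so both epimers should form in similar amounts and the 6S epimer is selected by separation after ring closure. Markovnikov regioselectivity follows from tertiary over primary radical stability, and the required chemoselectivity (alkene ahead of the aryl alkyne and the C2 methylene) rests on the unhindered 1,1-dialkyl alkene being the best hydrogen-atom acceptor present, on carrying the styrene as the much less reactive alkyne, and on neutral room-temperature conditions that also leave C4 unenolised.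

**Step 11**
Reactants: 24 methyl (4R,6S,8R)-4,6,8-trimethyl-3-oxo-16-phenyl-6-[(triethylsilyl)peroxy]hexadec-15-ynoate (with its 6R epimer)
Product: 26 methyl 2-[(3S,4R,6S)-3-hydroxy-4,6-dimethyl-6-[(2R)-2-methyl-10-phenyldec-9-yn-1-yl]-1,2-dioxan-3-yl]acetate, via hydroperoxy ketone 25 (not isolated)
Conditions: 48% aq. HF, MeCN, 0 °C; chromatographic separation of the C6 epimers
Reagents that add atoms: none
Why: Fluoride-driven Si–O cleavage frees the tertiary hydroperoxide, whose terminal oxygen adds 6-exo-trig to the C3 ketone; C3 is set under thermodynamic control through ring–chain tautomerism (axial anomeric OH, equatorial CH2CO2Me, 4-CH3 and C6 side chain), and the 6S and 6R dioxanols, now ring diastereomers, are parted by chromatography.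

**Step 12**
Reactants: 26 methyl 2-[(3S,4R,6S)-3-hydroxy-4,6-dimethyl-6-[(2R)-2-methyl-10-phenyldec-9-yn-1-yl]-1,2-dioxan-3-yl]acetate
Product: 27 methyl 2-[(3S,4R,6S)-3-hydroxy-4,6-dimethyl-6-[(2R,9Z)-2-methyl-10-phenyldec-9-en-1-yl]-1,2-dioxan-3-yl]acetate (CNP0217486.1)
Conditions: H2 (1 atm, stopped after 1 equiv), Pd/CaCO3 poisoned with Pb(OAc)2 (Lindlar catalyst), quinoline, EtOAc, 0 °C
Reagents that add atoms: none
Why: Lindlar semi-hydrogenation adds H2 syn on the poisoned palladium surface and so gives the Z-styrene, while the O–O bond, flanked by the fully substituted C3 and C6, should adsorb too poorly to be cleaved if uptake is stopped after one equivalent.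

**Compound list**

1 | phenylacetylene | C#Cc1ccccc1 | starting material
2 | 1,4-dibromobutane | BrCCCCBr | starting material
3 | lithium phenylacetylide | [Li]C#Cc1ccccc1 | intermediate
4 | (6-bromohex-1-yn-1-yl)benzene | BrCCCCC#Cc1ccccc1 | intermediate
5 | (S)-citronellyl bromide | CC(C)=CCC[C@H](C)CCBr | starting material
6 | (S)-citronellylmagnesium bromide | CC(C)=CCC[C@H](C)CC[Mg]Br | intermediate
7 | [(9R)-9,13-dimethyltetradec-12-en-1-yn-1-yl]benzene | CC(C)=CCC[C@H](C)CCCCCCC#Cc1ccccc1 | intermediate
8 | (6R)-2,6-dimethyl-14-phenyltetradec-13-yne-2,3-diol (both C3 epimers) | CC(C)(O)C(O)CC[C@H](C)CCCCCCC#Cc1ccccc1 | intermediate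
9 | (4R)-4-methyl-12-phenyldodec-11-ynal | O=CCC[C@H](C)CCCCCCC#Cc1ccccc1 | intermediate
10 | formaldehyde | C=O | starting material
11 | (4R)-4-methyl-2-methylidene-12-phenyldodec-11-ynal | O=CC(=C)C[C@H](C)CCCCCCC#Cc1ccccc1 | intermediate
12 | (4R)-4-methyl-2-methylidene-12-phenyldodec-11-yn-1-ol | OCC(=C)C[C@H](C)CCCCCCC#Cc1ccccc1 | intermediate
13 | [(9R)-11-(bromomethyl)-9-methyldodec-11-en-1-yn-1-yl]benzene | BrCC(=C)C[C@H](C)CCCCCCC#Cc1ccccc1 | intermediate
14 | (S)-4-benzyl-3-propionyloxazolidin-2-one | CCC(=O)N1[C@@H](Cc2ccccc2)COC1=O | starting material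
15 | sodium Z-enolate of 14 | [Na+].C/C=C(\[O-])N1[C@@H](Cc2ccccc2)COC1=O | intermediate
16 | (S)-4-benzyl-3-[(2R,6R)-2,6-dimethyl-4-methylidene-14-phenyltetradec-13-ynoyl]oxazolidin-2-one | O=C([C@H](C)CC(=C)C[C@H](C)CCCCCCC#Cc1ccccc1)N1[C@@H](Cc2ccccc2)COC1=O | intermediate
17 | (2R,6R)-2,6-dimethyl-4-methylidene-14-phenyltetradec-13-yneperoxoic acid | OOC(=O)[C@H](C)CC(=C)C[C@H](C)CCCCCCC#Cc1ccccc1 | intermediate
18 | (2R,6R)-2,6-dimethyl-4-methylidene-14-phenyltetradec-13-ynoic acid | OC(=O)[C@H](C)CC(=C)C[C@H](C)CCCCCCC#Cc1ccccc1 | intermediate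
19 | potassium methyl malonate | [K+].COC(=O)CC(=O)[O-] | starting material
20 | (2R,6R)-1-(imidazol-1-yl)-2,6-dimethyl-4-methylidene-14-phenyltetradec-13-yn-1-one | O=C([C@H](C)CC(=C)C[C@H](C)CCCCCCC#Cc1ccccc1)n1ccnc1 | intermediate
21 | methyl (4R,8R)-4,8-dimethyl-6-methylidene-3-oxo-16-phenylhexadec-15-ynoate | COC(=O)CC(=O)[C@H](C)CC(=C)C[C@H](C)CCCCCCC#Cc1ccccc1 | intermediate
22 | dioxygen | O=O | starting material
23 | triethylsilane | CC[SiH](CC)CC | starting material
24 | methyl (4R,6S,8R)-4,6,8-trimethyl-3-oxo-16-phenyl-6-[(triethylsilyl)peroxy]hexadec-15-ynoate | COC(=O)CC(=O)[C@H](C)C[C@@](C)(OO[Si](CC)(CC)CC)C[C@H](C)CCCCCCC#Cc1ccccc1 | intermediate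
25 | methyl (4R,6S,8R)-6-hydroperoxy-4,6,8-trimethyl-3-oxo-16-phenylhexadec-15-ynoate | COC(=O)CC(=O)[C@H](C)C[C@@](C)(OO)C[C@H](C)CCCCCCC#Cc1ccccc1 | intermediate
26 | methyl 2-[(3S,4R,6S)-3-hydroxy-4,6-dimethyl-6-[(2R)-2-methyl-10-phenyldec-9-yn-1-yl]-1,2-dioxan-3-yl]acetate | COC(=O)C[C@]1(O)OO[C@@](C)(C[C@H](C)CCCCCCC#Cc2ccccc2)C[C@H]1C | intermediate
27 | methyl 2-[(3S,4R,6S)-3-hydroxy-4,6-dimethyl-6-[(2R,9Z)-2-methyl-10-phenyldec-9-en-1-yl]-1,2-dioxan-3-yl]acetate | COC(=O)C[C@]1(O)OO[C@@](C)(C[C@H](C)CCCCCC/C=C\c2ccccc2)C[C@H]1C | target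

**Step count**

Total step count: 12.
Longest linear sequence: 12 steps (1 → 27). Compound 5 enters at step 2, 14 at step 7 and 19 at step 9.

**Steps most likely to fail**

**Step 10.**
- What may go wrong: the β-keto ester may exchange with the diketonate ligands and stall hydride formation. Aerobic oxidation at the C2 methylene may compete, and slow hydrogen-atom transfer to the aryl alkyne may erode the material.
- Fallback, from 21 back to 24: the ketone is taken out of play for the radical step.
  - NaBH4 in MeOH at −20 °C should give methyl (4R,8R)-3-hydroxy-4,8-dimethyl-6-methylidene-16-phenylhexadec-15-ynoate F1, as both C3 epimers, which is of no consequence.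
  - The same cobalt silylperoxidation then should give methyl (4R,6S,8R)-3-hydroxy-4,6,8-trimethyl-16-phenyl-6-[(triethylsilyl)peroxy]hexadec-15-ynoate F2, together with its 6R epimer.
  - NaHCO3-buffered Dess–Martin oxidation, which does not attack silyl peroxides, restores the C3 ketone and rejoins the route at 24.

**Step 12.**
- What may go wrong: the O–O bond may be hydrogenolysed through the small share of open hydroperoxide tautomer on palladium. Over-reduction of the styrene and Z-to-E isomerisation are also possible.
- Fallback, from 24 back to 27: the order of unmasking is inverted, so the catalyst only meets an acyclic, fully substituted silyl peroxide and no reductant follows ring closure.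
  - Lindlar semi-hydrogenation of 24 should give methyl (4R,6S,8R,15Z)-4,6,8-trimethyl-3-oxo-16-phenyl-6-[(triethylsilyl)peroxy]hexadec-15-enoate F3.
  - Aqueous HF in MeCN frees methyl (4R,6S,8R,15Z)-6-hydroperoxy-4,6,8-trimethyl-3-oxo-16-phenylhexadec-15-enoate F4, which is not isolated.
  - F4 closes to the hemiketal, and separation of the C6 epimers then delivers 27 directly.

**Step 11.**
- What may go wrong: the C6 epimers may co-elute. The hemiketals may streak or degrade on silica through ring–chain tautomerism, and the acid may slowly enolise C4.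
- Fallback, from 24 back to 26: the ring is locked as a peroxyketal for the separation.
  - Catalytic HCl in MeOH desilylates, cyclises and ketalises in one operation to methyl 2-[(3S,4R,6S)-3-methoxy-4,6-dimethyl-6-[(2R)-2-methyl-10-phenyldec-9-yn-1-yl]-1,2-dioxan-3-yl]acetate F5 and its 6R epimer.
  - These have no open form and should chromatograph cleanly.
  - Acetal hydrolysis of pure F5 through the peroxycarbenium ion (CF3CO2H, THF/H2O, 0 °C) returns to the route at 26.

**Further compounds**
F1 | step 10 | methyl (4R,8R)-3-hydroxy-4,8-dimethyl-6-methylidene-16-phenylhexadec-15-ynoate | COC(=O)CC(O)[C@H](C)CC(=C)C[C@H](C)CCCCCCC#Cc1ccccc1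
F2 | step 10 | methyl (4R,6S,8R)-3-hydroxy-4,6,8-trimethyl-16-phenyl-6-[(triethylsilyl)peroxy]hexadec-15-ynoate | COC(=O)CC(O)[C@H](C)C[C@@](C)(OO[Si](CC)(CC)CC)C[C@H](C)CCCCCCC#Cc1ccccc1
F3 | step 12 | methyl (4R,6S,8R,15Z)-4,6,8-trimethyl-3-oxo-16-phenyl-6-[(triethylsilyl)peroxy]hexadec-15-enoate | COC(=O)CC(=O)[C@H](C)C[C@@](C)(OO[Si](CC)(CC)CC)C[C@H](C)CCCCCC/C=C\c1ccccc1
F4 | step 12 | methyl (4R,6S,8R,15Z)-6-hydroperoxy-4,6,8-trimethyl-3-oxo-16-phenylhexadec-15-enoate | COC(=O)CC(=O)[C@H](C)C[C@@](C)(OO)C[C@H](C)CCCCCC/C=C\c1ccccc1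
F5 | step 11 | methyl 2-[(3S,4R,6S)-3-methoxy-4,6-dimethyl-6-[(2R)-2-methyl-10-phenyldec-9-yn-1-yl]-1,2-dioxan-3-yl]acetate | COC(=O)C[C@]1(OC)OO[C@@](C)(C[C@H](C)CCCCCCC#Cc2ccccc2)C[C@H]1C
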